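**Retrosynthetic overview**

1. Atom numbers follow the abietane skeleton: ring A = C1–C5 and C10, ring B = C5–C10, ring C = C8, C9, C11–C14; C20 = lactone carbonyl on C10; C18/C19 = CH3/CH2OH on C4.
2. Target ⇒ cleavage of one O-methyl and one MOM group ⇒ oxidation of a 1,2,4-trimethoxyarene to the quinone ⇒ tetracyclic aryl lactone 25.
3. 25 ⇒ monocyclic dihydropyranone 24: bonds C4–C5 and C9–C10 are cut together; forward, one radical cascade closes ring A and then ring B, which completes the bicyclo[2.2.2] lactone.
4. Enabling feature: the α,β-unsaturated δ-lactone ring O–C20(=O)–C10=C5–C6–C7, whose β-carbon C5 accepts the C4 radical while its α-carbon C10 lies 1,4 across the ring from C7 and the aryl carbon C9.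
5. 24 ⇒ ring-closing metathesis ⇒ ester of syn-alkoxy alcohol 10 (C6, C7 from asymmetric alkoxyallylboration of aldehyde 6) with acrylic acid 20 (C1–C4, C10, C18–C20); ring order: C (bought), lactone, A, B.

Key step: step 13

Assumption: allyl methoxymethyl ether 7 and (−)-B-methoxydiisopinocampheylborane are taken as purchasable; the borane made from (+)-α-pinene is expected to attack aldehyde 6 with the same facial sense as in the allylation of benzaldehyde to the (S)-alcohol.

**Route**

Step 1
Reactants: 1 1,2,4-trimethoxybenzene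
Product: 3 2-(2,3,6-trimethoxyphenyl)propan-2-ol, via aryllithium 2 (not isolated)
Conditions: n-BuLi, THF, 0 °C to rt; acetone, −78 °C to rt; H2O
Reagents that add atoms: acetone, CC(C)=O
Why: Directed ortho-lithiation at the position flanked by two methoxy groups, followed by 1,2-addition of the aryllithium to acetone.

Step 2
Reactants: 3 2-(2,3,6-trimethoxyphenyl)propan-2-ol
Product: 4 1,2,4-trimethoxy-3-(propan-2-yl)benzene
Conditions: Et3SiH, CF3CO2H, CH2Cl2, 0 °C to rt
Reagents that add atoms: none
Why: Ionic hydrogenation, in which the acid ionises the tertiary benzylic alcohol and the silane delivers hydride to the cation.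

Step 3
Reactants: 4 1,2,4-trimethoxy-3-(propan-2-yl)benzene
Product: 6 2,4,5-trimethoxy-3-(propan-2-yl)benzaldehyde, via iminium chloride 5 (not isolated)
Conditions: POCl3, DMF, 0 to 70 °C; then H2O, 0 °C
Reagents that add atoms: N,N-dimethylformamide, CN(C)C=O; water, O
Why: Vilsmeier–Haack formylation at the free position that is para to one methoxy group and ortho to another (the later C8), followed by hydrolysis of the iminium salt.

Step 4
Reactants: 6 2,4,5-trimethoxy-3-(propan-2-yl)benzaldehyde; 7 3-(methoxymethoxy)prop-1-ene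
Product: 10 (1R,2R)-2-(methoxymethoxy)-1-[2,4,5-trimethoxy-3-(propan-2-yl)phenyl]but-3-en-1-ol, via allyllithium 8 (not isolated), via allylborane 9 (not isolated)
Conditions: 7, s-BuLi, THF, −78 °C; (−)-B-methoxydiisopinocampheylborane; BF3·OEt2; 6, −78 °C; then NaOH, H2O2, 0 °C to rt
Reagents that add atoms: none
Why: Asymmetric alkoxyallylboration through a closed chair transition state, in which the Z geometry of the γ-alkoxyallylborane gives the syn relation of C6 and C7 and the isopinocampheyl groups choose the aldehyde face.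

Step 5
Reactants: 11 1-bromo-3-chloropropane; 12 prop-2-yn-1-ol
Product: 14 2-(3-chloropropyl)prop-2-en-1-ol, via Grignard reagent 13 (not isolated)
Conditions: 11, Mg, THF, 0 °C to rt; then 12 (0.4 equiv), CuI (10 mol %), THF–Et2O, −20 °C to rt; H2O
Reagents that add atoms: none
Why: Copper-catalysed carbomagnesiation of propargyl alcohol, in which the magnesium alkoxide directs the alkyl group to the internal alkyne carbon and hydrolysis gives the 2-substituted allyl alcohol.

Step 6
Reactants: 14 2-(3-chloropropyl)prop-2-en-1-ol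
Product: 15 tert-butyl[(5-chloro-2-methylidenepentyl)oxy]dimethylsilane
Conditions: TBSCl, imidazole, DMF, rt
Reagents that add atoms: tert-butyldimethylsilyl chloride, CC(C)(C)[Si](C)(C)Cl
Why: Silyl ether formation masks the hydroxyl group for the basic steps that follow.

Step 7
Reactants: 15 tert-butyl[(5-chloro-2-methylidenepentyl)oxy]dimethylsilane; 16 triethyl phosphonoacetate
Product: 18 ethyl 7-[(tert-butyldimethylsilyl)oxy]-2-(diethoxyphosphoryl)-6-methylideneheptanoate, via sodium phosphonate 17 (not isolated)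
Conditions: 16, NaH, THF–DMF, 0 °C; then 15, NaI (10 mol %), 60 °C
Reagents that add atoms: none
Why: SN2 alkylation of the stabilised phosphonate carbanion, helped by in situ Finkelstein exchange of the chloride.

Step 8
Reactants: 18 ethyl 7-[(tert-butyldimethylsilyl)oxy]-2-(diethoxyphosphoryl)-6-methylideneheptanoate
Product: 19 ethyl 7-[(tert-butyldimethylsilyl)oxy]-2,6-dimethylideneheptanoate
Conditions: aqueous HCHO, K2CO3, THF–H2O, rt to 40 °C
Reagents that add atoms: formaldehyde, C=O
Why: Horner–Wadsworth–Emmons methylenation with formaldehyde gives the 2-substituted acrylate.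

Step 9
Reactants: 19 ethyl 7-[(tert-butyldimethylsilyl)oxy]-2,6-dimethylideneheptanoate
Product: 20 7-[(tert-butyldimethylsilyl)oxy]-2,6-dimethylideneheptanoic acid
Conditions: LiOH, THF–H2O, rt; then aqueous HCl to pH 4, 0 °C
Reagents that add atoms: lithium hydroxide, [Li+].[OH-]
Why: Ester saponification, which the primary silyl ether and both 1,1-disubstituted alkenes should survive.

Step 10
Reactants: 10 (1R,2R)-2-(methoxymethoxy)-1-[2,4,5-trimethoxy-3-(propan-2-yl)phenyl]but-3-en-1-ol; 20 7-[(tert-butyldimethylsilyl)oxy]-2,6-dimethylideneheptanoic acid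
Product: 22 (1R,2R)-2-(methoxymethoxy)-1-[2,4,5-trimethoxy-3-(propan-2-yl)phenyl]but-3-en-1-yl 7-[(tert-butyldimethylsilyl)oxy]-2,6-dimethylideneheptanoate, via mixed anhydride 21 (not isolated)
Conditions: 20, 2,4,6-trichlorobenzoyl chloride, Et3N, THF, rt; then 10, DMAP, toluene, rt
Reagents that add atoms: none
Why: Yamaguchi esterification through the mixed anhydride acylates the hindered benzylic alcohol without touching either stereocentre.

Step 11
Reactants: 22 (1R,2R)-2-(methoxymethoxy)-1-[2,4,5-trimethoxy-3-(propan-2-yl)phenyl]but-3-en-1-yl 7-[(tert-butyldimethylsilyl)oxy]-2,6-dimethylideneheptanoate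
Product: 23 (5R,6R)-3-(4-{[(tert-butyldimethylsilyl)oxy]methyl}pent-4-en-1-yl)-5-(methoxymethoxy)-6-[2,4,5-trimethoxy-3-(propan-2-yl)phenyl]-5,6-dihydro-2H-pyran-2-one
Conditions: second-generation Grubbs catalyst RuCl2(=CHPh)(PCy3)(H2IMes) (5–10 mol %), toluene (5 mM), 80 °C
Reagents that add atoms: none
Why: Ring-closing metathesis between the vinyl group and the acrylate gives the six-membered unsaturated lactone (the C5=C10 bond), while the hindered 1,1-disubstituted allyl silyl ether alkene should stay out.

Step 12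
Reactants: 23 (5R,6R)-3-(4-{[(tert-butyldimethylsilyl)oxy]methyl}pent-4-en-1-yl)-5-(methoxymethoxy)-6-[2,4,5-trimethoxy-3-(propan-2-yl)phenyl]-5,6-dihydro-2H-pyran-2-one
Product: 24 (5R,6R)-3-[4-(hydroxymethyl)pent-4-en-1-yl]-5-(methoxymethoxy)-6-[2,4,5-trimethoxy-3-(propan-2-yl)phenyl]-5,6-dihydro-2H-pyran-2-one
Conditions: HF·pyridine, pyridine, THF, 0 °C to rt
Reagents that add atoms: none
Why: Fluoride-mediated desilylation frees the C19 hydroxyl, which the key step needs, while lactone and MOM ether should survive buffered HF.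

Step 13
Reactants: 24 (5R,6R)-3-[4-(hydroxymethyl)pent-4-en-1-yl]-5-(methoxymethoxy)-6-[2,4,5-trimethoxy-3-(propan-2-yl)phenyl]-5,6-dihydro-2H-pyran-2-one
Product: 25 (4S,5S,6R,7R,10R)-19-hydroxy-11,12,14-trimethoxy-6-(methoxymethoxy)abieta-8,11,13-trien-20,7-olide
Conditions: Co(C36H52N2O2) [Co(salen), divalent cobalt, salen = N,N′-bis(3,5-di-tert-butylsalicylidene)cyclohexane-1,2-diamine dianion] (10 mol %), N-fluoro-2,4,6-trimethylpyridinium tetrafluoroborate (1.5 equiv), PhSiH3 (1.5 equiv), (CF3)2CHOH (5 mM), 0 °C to rt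
Reagents that add atoms: none
Why: Proposed new method: a cobalt hydride formed from the Co(salen) complex, the N–F oxidant and PhSiH3 transfers a hydrogen atom to the CH2 terminus of the 1,1-disubstituted alkene (the enoate is electron-poor and trisubstituted and is left alone), the nucleophilic tertiary C4 radical adds to the β-carbon C5 of the unsaturated δ-lactone (Giese addition; C10 is fully substituted and polarity-mismatched), and the resulting C10 α-acyl radical attacks the electron-rich aryl carbon C9 across the boat form of the lactone before trivalent cobalt oxidises the cyclohexadienyl radical and a proton is lost; the closest known reaction type is the cobalt-catalysed hydrogen-atom-transfer radical bicyclization of aryl dienes that carry an electron-poor central alkene and end on the arene, which has not been shown for a lactone-bridged substrate of this kind. Ring A closes by 6-endo-trig radical addition (bond C4–C5) and ring B, and with it the bicyclo[2.2.2] lactone, by six-membered ortho attack on the arene (homolytic aromatic substitution, bond C9–C10). C5 is controlled by the C6 stereocentre (attack anti to the pseudoaxial OMOM group) and C10 by the tether, because C9 can reach C10 only on the face that carries the C7 aryl group, which is opposite to the new C4–C5 bond and gives the trans relation of H5 and C20. C4 is not fixed by the ring system, and for this reason the C19 hydroxyl is left free: only the transition state with CH2OH over the lactone ring (the later axial position, syn to C20) allows an O–H···O=C20 hydrogen bond, which the donor solvent (CF3)2CHOH should not break and which also activates the acceptor, while the hydrogen atom from cobalt turns the other alkene carbon into the equatorial C18 methyl group. The step needs the C10 radical to attack C9 faster than it is reduced or loses a β-hydrogen, which the fixed cis placement of aryl group and radical lobe on the six-membered lactone and the electron-rich arene should secure.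

Step 14
Reactants: 25 (4S,5S,6R,7R,10R)-19-hydroxy-11,12,14-trimethoxy-6-(methoxymethoxy)abieta-8,11,13-trien-20,7-olide
Product: 26 (4S,5S,6R,7R,10R)-19-hydroxy-12-methoxy-6-(methoxymethoxy)-11,14-dioxoabieta-8,12-dien-20,7-olide
Conditions: (NH4)2Ce(NO3)6 (2.5 equiv), MeCN–H2O, 0 °C
Reagents that add atoms: water, O
Why: Oxidative demethylation of the para-dimethoxy pair at C11 and C14 by tetravalent cerium gives the 2-methoxy-1,4-benzoquinone, and the bridgehead C7 cannot ionise or form a quinone methide.

Step 15
Reactants: 26 (4S,5S,6R,7R,10R)-19-hydroxy-12-methoxy-6-(methoxymethoxy)-11,14-dioxoabieta-8,12-dien-20,7-olide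
Product: 27 (4S,5S,6R,7R,10R)-6,12,19-trihydroxy-11,14-dioxoabieta-8,12-dien-20,7-olide (CNP0339604.1)
Conditions: BCl3 (excess), CH2Cl2, −78 to 0 °C; then H2O
Reagents that add atoms: none
Why: Lewis-acid ether cleavage, in which BCl3 removes the MOM acetal at O6 and, through chelation with the C11 carbonyl, the vinylogous methyl ester at O12.

**Compound list**

1 | 1,2,4-trimethoxybenzene | COc1ccc(OC)c(OC)c1 | starting material
2 | (2,3,6-trimethoxyphenyl)lithium | COc1ccc(OC)c(OC)c1[Li] | intermediate
3 | 2-(2,3,6-trimethoxyphenyl)propan-2-ol | COc1ccc(OC)c(OC)c1C(C)(C)O | intermediate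
4 | 1,2,4-trimethoxy-3-(propan-2-yl)benzene | COc1ccc(OC)c(OC)c1C(C)C | intermediate
5 | N,N-dimethyl[2,4,5-trimethoxy-3-(propan-2-yl)phenyl]methaniminium chloride | C[N+](C)=Cc1cc(OC)c(OC)c(C(C)C)c1OC.[Cl-] | intermediate
6 | 2,4,5-trimethoxy-3-(propan-2-yl)benzaldehyde | O=Cc1cc(OC)c(OC)c(C(C)C)c1OC | intermediate
7 | 3-(methoxymethoxy)prop-1-ene (allyl methoxymethyl ether) | C=CCOCOC | starting material
8 | (Z)-[3-(methoxymethoxy)prop-2-en-1-yl]lithium | COCO/C=C\C[Li] | intermediate
9 | (Z)-[3-(methoxymethoxy)prop-2-en-1-yl]diisopinocampheylborane (isopinocampheyl groups from (+)-α-pinene) | COCO/C=C\CB([C@@H]1C[C@@H]2C[C@H]([C@H]1C)C2(C)C)[C@@H]1C[C@@H]2C[C@H]([C@H]1C)C2(C)C | intermediate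
10 | (1R,2R)-2-(methoxymethoxy)-1-[2,4,5-trimethoxy-3-(propan-2-yl)phenyl]but-3-en-1-ol | CC(C)c1c(OC)c(OC)cc(c1OC)[C@@H](O)[C@H](OCOC)C=C | intermediate
11 | 1-bromo-3-chloropropane | ClCCCBr | starting material
12 | prop-2-yn-1-ol | C#CCO | starting material
13 | (3-chloropropyl)magnesium bromide | ClCCC[Mg]Br | intermediate
14 | 2-(3-chloropropyl)prop-2-en-1-ol | OCC(=C)CCCCl | intermediate
15 | tert-butyl[(5-chloro-2-methylidenepentyl)oxy]dimethylsilane | CC(C)(C)[Si](C)(C)OCC(=C)CCCCl | intermediate
16 | triethyl phosphonoacetate | CCOC(=O)CP(=O)(OCC)OCC | starting material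
17 | sodium salt of triethyl phosphonoacetate | CCOC(=O)[CH-]P(=O)(OCC)OCC.[Na+] | intermediate
18 | ethyl 7-[(tert-butyldimethylsilyl)oxy]-2-(diethoxyphosphoryl)-6-methylideneheptanoate | CCOC(=O)C(CCCC(=C)CO[Si](C)(C)C(C)(C)C)P(=O)(OCC)OCC | intermediate
19 | ethyl 7-[(tert-butyldimethylsilyl)oxy]-2,6-dimethylideneheptanoate | CCOC(=O)C(=C)CCCC(=C)CO[Si](C)(C)C(C)(C)C | intermediate
20 | 7-[(tert-butyldimethylsilyl)oxy]-2,6-dimethylideneheptanoic acid | OC(=O)C(=C)CCCC(=C)CO[Si](C)(C)C(C)(C)C | intermediate
21 | mixed anhydride of 20 with 2,4,6-trichlorobenzoic acid | C=C(CCCC(=C)CO[Si](C)(C)C(C)(C)C)C(=O)OC(=O)c1c(Cl)cc(Cl)cc1Cl | intermediate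
22 | (1R,2R)-2-(methoxymethoxy)-1-[2,4,5-trimethoxy-3-(propan-2-yl)phenyl]but-3-en-1-yl 7-[(tert-butyldimethylsilyl)oxy]-2,6-dimethylideneheptanoate | CC(C)c1c(OC)c(OC)cc(c1OC)[C@@H](OC(=O)C(=C)CCCC(=C)CO[Si](C)(C)C(C)(C)C)[C@H](OCOC)C=C | intermediate
23 | (5R,6R)-3-(4-{[(tert-butyldimethylsilyl)oxy]methyl}pent-4-en-1-yl)-5-(methoxymethoxy)-6-[2,4,5-trimethoxy-3-(propan-2-yl)phenyl]-5,6-dihydro-2H-pyran-2-one | CC(C)c1c(OC)c(OC)cc(c1OC)[C@H]1OC(=O)C(CCCC(=C)CO[Si](C)(C)C(C)(C)C)=C[C@H]1OCOC | intermediate
24 | (5R,6R)-3-[4-(hydroxymethyl)pent-4-en-1-yl]-5-(methoxymethoxy)-6-[2,4,5-trimethoxy-3-(propan-2-yl)phenyl]-5,6-dihydro-2H-pyran-2-one | CC(C)c1c(OC)c(OC)cc(c1OC)[C@H]1OC(=O)C(CCCC(=C)CO)=C[C@H]1OCOC | intermediate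
25 | (4S,5S,6R,7R,10R)-19-hydroxy-11,12,14-trimethoxy-6-(methoxymethoxy)abieta-8,11,13-trien-20,7-olide | CC(C)c1c(OC)c(OC)c2c(c1OC)[C@H]1OC(=O)[C@@]23CCC[C@](C)(CO)[C@@H]3[C@H]1OCOC | intermediate
26 | (4S,5S,6R,7R,10R)-19-hydroxy-12-methoxy-6-(methoxymethoxy)-11,14-dioxoabieta-8,12-dien-20,7-olide | CC(C)C1=C(OC)C(=O)C2=C(C1=O)[C@H]1OC(=O)[C@@]23CCC[C@](C)(CO)[C@@H]3[C@H]1OCOC | intermediate
27 | (4S,5S,6R,7R,10R)-6,12,19-trihydroxy-11,14-dioxoabieta-8,12-dien-20,7-olide | CC(C)C1=C(O)C(=O)C2=C(C1=O)[C@H]1OC(=O)[C@@]23CCC[C@](C)(CO)[C@@H]3[C@H]1O | target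

**Step count and risks**

Total step count: 15. Longest linear sequence: 11 steps (steps 5 to 15, from 11 and 12); the arene branch reaches 27 in 10 steps.

Steps most likely to fail:

Step 13 (proposed new method). Two processes may fail. After ring A has closed, the C10 radical may be reduced or lose a β-hydrogen before it attacks C9, so that ring B stays open. The hydrogen bond may also steer the C4 centre too weakly, so that methyl and hydroxymethyl are not told apart. The fallback is stepwise and uses known reaction types. It sets out from 24: a reductive hydrogen-atom-transfer Giese cyclization (Fe(acac)3, PhSiH2(O-i-Pr), THF, rt) should close ring A only and give the 9,10-seco lactone F1, at which stage C4 epimers can be separated. N-Bromosuccinimide in MeCN should then brominate the only free arene position C9 to give the aryl bromide F2. A palladium-catalysed intramolecular α-arylation of the lactone enolate (Pd2(dba)3, P(t-Bu)3, LiN(SiMe3)2 3 equiv, toluene, 60 °C) should form the C9–C10 bond and come back to the route at 25.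

Step 14. The oxidation may take the wrong pair of oxygens (ortho-quinone from C11/C12) or over-oxidise the electron-rich ring. The fallback sets out from 25: BBr3 (CH2Cl2, −78 to 0 °C) should cleave all three aryl methyl ethers and the MOM group to the hydroxyhydroquinone F3; the bridgehead C7 protects the benzylic lactone from ionisation. Air oxidation of this benzene-1,2,4-triol (O2, MeOH, rt) should then give the hydroxyquinone and come back to the route at 27, replacing steps 14 and 15.

Step 11. Ring closure at the 1,1-disubstituted acrylate may be slow, so that intermolecular metathesis of the vinyl group competes. The fallback forms the C5=C10 bond by olefination and sets out from 10 and 18. Oxidative cleavage of the vinyl group of 10 (OsO4 catalytic, NaIO4, 2,6-lutidine, dioxane–H2O) should give the aldehyde F4, to be used without delay. Saponification of 18 (LiOH, THF–H2O) should give the phosphono acid F5. Carbodiimide coupling (DCC, DMAP, CH2Cl2) should give the phosphonate ester F6, and an intramolecular Horner–Wadsworth–Emmons reaction (LiCl, i-Pr2NEt, MeCN) should close the lactone and come back to the route at 23, replacing steps 8 to 11.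

**Further compounds**

F1 | step 13 | (4S,5R,6R,7R)-19-hydroxy-11,12,14-trimethoxy-6-(methoxymethoxy)-9,10-secoabieta-8,11,13-trien-20,7-olide (either C10 epimer) | CC(C)c1c(OC)c(OC)cc(c1OC)[C@H]1OC(=O)C2CCC[C@](C)(CO)[C@@H]2[C@H]1OCOC
F2 | step 13 | 9-bromo derivative of F1 | CC(C)c1c(OC)c(OC)c(Br)c(c1OC)[C@H]1OC(=O)C2CCC[C@](C)(CO)[C@@H]2[C@H]1OCOC
F3 | step 14 | (4S,5S,6R,7R,10R)-6,11,12,14,19-pentahydroxyabieta-8,11,13-trien-20,7-olide | CC(C)c1c(O)c(O)c2c(c1O)[C@H]1OC(=O)[C@@]23CCC[C@](C)(CO)[C@@H]3[C@H]1O
F4 | step 11 | (2S,3R)-3-hydroxy-2-(methoxymethoxy)-3-[2,4,5-trimethoxy-3-(propan-2-yl)phenyl]propanal | CC(C)c1c(OC)c(OC)cc(c1OC)[C@@H](O)[C@H](OCOC)C=O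
F5 | step 11 | 7-[(tert-butyldimethylsilyl)oxy]-2-(diethoxyphosphoryl)-6-methylideneheptanoic acid | OC(=O)C(CCCC(=C)CO[Si](C)(C)C(C)(C)C)P(=O)(OCC)OCC
F6 | step 11 | ester of F5 with the C3 hydroxyl of F4 | CC(C)c1c(OC)c(OC)cc(c1OC)[C@@H](OC(=O)C(CCCC(=C)CO[Si](C)(C)C(C)(C)C)P(=O)(OCC)OCC)[C@H](OCOC)C=O
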